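**Retrosynthesis**
- The target is an achiral tridepside, A–B–C, with two aryl ester bonds. There are no stereocenters, and no aromatic rings need to be built.
- Disconnect the two ester bonds. A is 2,4,5-trihydroxy-6-methylbenzoic acid. B is 4-hydroxy-2-methoxy-6-methylbenzoic acid. C is orsellinic acid acylated at its 4-OH.
- All three units come from orsellinate. Ring A needs one extra C5 hydroxylation, which is an Elbs persulfate oxidation para to the 2-OH.
- Protecting groups are Bn on the A phenols and the C acid, and allyl on B-4-OH. Allyl is removed by Pd(0) between the two couplings. The last step is one global hydrogenolysis.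

Assumptions:
- Only organic substrates are numbered. Small reagents are named with SMILES in each step.
- Elbs oxidation of methyl orsellinate is taken to hydroxylate C5, para to the 2-OH.

**Step 1**
Reactants: 1 methyl orsellinate (methyl 2,4-dihydroxy-6-methylbenzoate)
Product: 2 methyl 2,4,5-trihydroxy-6-methylbenzoate
Conditions: K2S2O8, aq NaOH, 0 °C → rt, 24 h; then aq HCl, 80 °C
Reagents that add atoms: potassium persulfate, [K+].[K+].[O-]S(=O)(=O)OOS(=O)(=O)[O-] (supplies the new ring O)
Why: Elbs persulfate oxidation of the phenolate gives the C5 aryl sulfate, para to the 2-O⁻, and acid hydrolysis then releases the C5 phenol. Nothing is chiral.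

**Step 2**
Reactants: 2
Product: 3 methyl 2,4,5-tris(benzyloxy)-6-methylbenzoate
Conditions: BnBr (4 equiv), K2CO3, DMF, 60 °C, N2
Reagents that add atoms: benzyl bromide, BrCc1ccccc1
Why: Williamson O-benzylation of all three phenols, including the chelated 2-OH at elevated temperature, under N2 to protect the hydroquinone/catechol ring.

**Step 3**
Reactants: 3
Product: 4 2,4,5-tris(benzyloxy)-6-methylbenzoic acid
Conditions: KOH, EtOH/H2O, reflux; then HCl
Reagents that add atoms: water/hydroxide, O
Why: Saponification of the hindered methyl ester under forcing conditions; the benzyl ethers are base-stable.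

**Step 4**
Reactants: 1 methyl orsellinate
Product: 5 methyl 4-(allyloxy)-2-hydroxy-6-methylbenzoate
Conditions: allyl bromide, K2CO3, acetone, reflux
Reagents that add atoms: allyl bromide, C=CCBr
Why: Williamson alkylation is selective for the 4-OH, because the 2-OH is locked in a hydrogen bond to the ester carbonyl.

**Step 5**
Reactants: 5
Product: 6 methyl 4-(allyloxy)-2-methoxy-6-methylbenzoate
Conditions: MeI, K2CO3, DMF, 50 °C
Reagents that add atoms: methyl iodide, CI
Why: O-methylation of the remaining chelated phenol forms the 2-OMe of ring B.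

**Step 6**
Reactants: 6
Product: 7 4-(allyloxy)-2-methoxy-6-methylbenzoic acid
Conditions: KOH, EtOH/H2O, reflux; then HCl
Reagents that add atoms: water/hydroxide, O
Why: Ester saponification; the aryl allyl ether and aryl methyl ether are base-stable.

**Step 7**
Reactants: 8 orsellinic acid (2,4-dihydroxy-6-methylbenzoic acid)
Product: 9 benzyl orsellinate (benzyl 2,4-dihydroxy-6-methylbenzoate)
Conditions: BnBr, NaHCO3, DMF, rt
Reagents that add atoms: benzyl bromide, BrCc1ccccc1
Why: Only the carboxylate is nucleophilic enough under mild bicarbonate, so the phenols stay free (carboxylate O-alkylation).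

**Step 8**
Reactants: 7 and 9
Product: 10 benzyl 4-[(4-allyloxy-2-methoxy-6-methylbenzoyl)oxy]-2-hydroxy-6-methylbenzoate
Conditions: DCC, DMAP (cat.), CH2Cl2, 0 °C → rt
Reagents that add atoms: none
Why: Steglich esterification occurs at the free 4-OH of 9, because the 2-OH is chelated to the ester and is unreactive. This forms the B–C depside bond.

**Step 9**
Reactants: 10
Product: 11 benzyl 2-hydroxy-4-[(4-hydroxy-2-methoxy-6-methylbenzoyl)oxy]-6-methylbenzoate
Conditions: Pd(PPh3)4 (5 mol%), PhSiH3, CH2Cl2, rt
Reagents that add atoms: none (the allyl group leaves as propene and H goes onto oxygen)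
Why: Pd(0)-catalysed deallylation through a π-allyl with a hydride scavenger is neutral, so the aryl esters and the benzyl ester survive.

**Step 10**
Reactants: 11 and 4
Product: 12 benzyl 4-[[4-[2,4,5-tris(benzyloxy)-6-methylbenzoyl]oxy-2-methoxy-6-methylbenzoyl]oxy]-2-hydroxy-6-methylbenzoate
Conditions: DCC, DMAP (cat.), CH2Cl2, 0 °C → rt
Reagents that add atoms: none
Why: Steglich esterification of the unhindered free 4-OH of ring B with acid 4 forms the A–B depside bond, with the chelated 2-OH of ring C left alone.

**Step 11**
Reactants: 12
Product: 13 the target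
Conditions: H2 (1 atm), 10% Pd/C, THF/EtOAc, rt, then rapid filtration under Ar
Reagents that add atoms: none (only hydrogen is added)
Why: Hydrogenolysis removes the three aryl benzyl ethers and the benzyl ester together. The aryl esters and the aryl methyl ether are unaffected, and the molecule is achiral.

**Compound list**
1 | methyl orsellinate | COC(=O)c1c(C)cc(O)cc1O | starting material
2 | methyl 2,4,5-trihydroxy-6-methylbenzoate | COC(=O)c1c(C)c(O)c(O)cc1O | intermediate
3 | methyl 2,4,5-tris(benzyloxy)-6-methylbenzoate | COC(=O)c1c(C)c(OCc2ccccc2)c(OCc2ccccc2)cc1OCc1ccccc1 | intermediate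
4 | 2,4,5-tris(benzyloxy)-6-methylbenzoic acid | OC(=O)c1c(C)c(OCc2ccccc2)c(OCc2ccccc2)cc1OCc1ccccc1 | intermediate
5 | methyl 4-(allyloxy)-2-hydroxy-6-methylbenzoate | COC(=O)c1c(C)cc(OCC=C)cc1O | intermediate
6 | methyl 4-(allyloxy)-2-methoxy-6-methylbenzoate | COC(=O)c1c(C)cc(OCC=C)cc1OC | intermediate
7 | 4-(allyloxy)-2-methoxy-6-methylbenzoic acid | OC(=O)c1c(C)cc(OCC=C)cc1OC | intermediate
8 | orsellinic acid | OC(=O)c1c(C)cc(O)cc1O | starting material
9 | benzyl orsellinate | O=C(OCc1ccccc1)c1c(C)cc(O)cc1O | intermediate
10 | B–C depside with 4-allyl ether and benzyl ester | C=CCOc1cc(C)c(C(=O)Oc2cc(C)c(C(=O)OCc3ccccc3)c(O)c2)c(OC)c1 | intermediate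
11 | B–C depside with free 4-OH | COc1cc(O)cc(C)c1C(=O)Oc1cc(C)c(C(=O)OCc2ccccc2)c(O)c1 | intermediate
12 | fully benzylated tridepside | COc1cc(OC(=O)c2c(C)c(OCc3ccccc3)c(OCc3ccccc3)cc2OCc2ccccc2)cc(C)c1C(=O)Oc1cc(C)c(C(=O)OCc2ccccc2)c(O)c1 | intermediate
13 | target | COc1cc(OC(=O)c2c(O)cc(O)c(O)c2C)cc(C)c1C(=O)Oc1cc(C)c(C(=O)O)c(O)c1 | target

**Totals**
- Total steps: 11.
- Longest linear sequence: 7 steps (1 → 5 → 6 → 7 → 10 → 11 → 12 → 13).

**Three steps most likely to fail**
1. **Step 1 (Elbs oxidation).** The yield may be low, and C3 or quinone products may form.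
   - Fallback: 2,4-di-O-benzylate the orsellinate, then formylate C5 selectively under Vilsmeier conditions (the 1,3-dialkoxy pattern favours the ortho/para position over the position between the two oxygens). Then do a Baeyer–Villiger/Dakin oxidation of the aldehyde with mCPBA followed by hydrolysis, and benzylate the new OH.
2. **Step 10 (hindered A–B coupling).** Acid 4 is 2,6-disubstituted, so N-acylurea formation may compete.
   - Fallback: reverse the assembly order. Acylate B-4-OH (as its allyl ester) with the acid chloride of 4, remove the allyl ester with Pd(0), and couple the resulting acid to 9.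
3. **Step 11 (global hydrogenolysis).** The hydroquinone/catechol product is air-sensitive and could be over-reduced or oxidised to a quinone.
   - Fallback: protect ring A and the C acid as p-methoxybenzyl ethers and ester instead of benzyl, and remove them with TFA/anisole in CH2Cl2 at 0 °C, which avoids hydrogenation entirely.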